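## The problem

The target, methyl (13E)-ent-16-formyloxy-6α-hydroxy-17-oxolabda-7,13-dien-15-oate (23), is a trans-fused decalin (ring A: C1–C5 and C10, with a gem-dimethyl C4; ring B: C5–C10) that carries a six-carbon chain on C9. Four contiguous stereocentres line ring B (C5, C6, C9 and the quaternary C10), and C10 cannot be corrected once made, so it must be set early and with absolute control; no chiral-pool terpene of the ent series already carries the C6 oxygen. Once C10 stands, its axial methyl can steer reagents to the opposite face of C9, which gives the required configuration there (H-9 anti, C11 syn to the methyl), but at C6 the same shielding sends a kinetic hydride to the wrong face, so the equatorial C6 hydroxyl has to come from thermodynamic control. Ring B ends as a γ-hydroxy-α,β-unsaturated aldehyde (C6–OH, C7=C8, formyl C17), which does not tolerate hydrides, ylides or strong base. The side chain ends in a trisubstituted enoate whose allylic formate on C16 is lost to the mildest base, and whose wrong C13=C14 isomer would close to a butenolide, so the alkene must be made stereospecifically. The feature that opens a short entry is the substitution pattern of ring B: oxygen on C6, the C7=C8 alkene, one-carbon branches on C8 (C17) and C10 (the angular methyl) and, with C9 written as a carbonyl, the para-quinone monoketal of 2,6-dimethylphenol. In that symmetric dienone C5 and C7 are homotopic β-carbons, so one enantioselective conjugate addition at C5 and alkylation of the enolate at C10 set both ring-fusion centres and attach both arms of ring A.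

## Retrosynthesis

**23 to 22 and 21.** No skeletal bond is cut. The C6 hydroxyl of 23 is released from silyl ether 22 by fluoride under weakly acidic conditions, the one deprotection that the formate, enal and enoate all tolerate. 22 is traced to 21 by removing the C17 aldehyde oxygen. The C8 methyl is the carbon that the dienone brings along, and a late allylic C–H oxidation keeps the aldehyde out of every step that uses boranes or ylides. Carrying a C17 oxygen from the start would cost a halogenation, a substitution and extra protecting-group steps. The forward reaction must pick the methyl on the more substituted end of the electron-rich ring alkene and leave the electron-poor side-chain alkene alone.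

**21 to 20, and 20 to 16 plus 18.** The formate C–O bond is cut first, so the most labile group is put on after the last basic step. Then C12–C13 is cut, between an sp3 borane derived from vinyl compound 16 and the sp2 iodide 18. This cut is preferred to C13=C14 olefination of an alkoxymethyl ketone, which gives no reliable geometry. It is also preferred to an sp3–sp3 union at C11, a hindered carbon next to an allylic hydrogen and prone to elimination. The precursor 16 is a C12 bicycle with no side-chain functionality. The coupling must proceed with retention at C13, so that the chain ends up cis to the ester.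

**18 to 17.** The C13–I and C14–H bonds are cut. Anti addition of hydrogen iodide to the commercial ynoate 17 puts iodine cis to the ester in one step, and the hydroxymethyl group trans to it, where it cannot lactonise.

**16 to 15, 14 and 13.** The O–Si bond, then the C11=C12 alkene (one-carbon olefination of aldehyde 14), then the aldehyde oxidation level are removed in turn, arriving at diol 13. C12 is added as a methylene because a two-carbon nucleophile cannot be added to the hindered C9 carbonyl with control of C9. The aldehyde 14 is β,γ-unsaturated and must be made and consumed under near-neutral, cold conditions.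

**13 to 12.** Only the C6–H bond is cut. The C6 ketone is reduced before any ester is present, so that an equilibrating aluminium alkoxide reduction can be used. Kinetic hydride delivery anti to the C10 methyl would give the axial epimer.

**12 to 10.** The C2 sulfonyl group and the C6 dimethyl ketal are restored. The sulfone is removed reductively only at this stage, where no enone is present to compete for electrons. The ketal has masked C6 until then, so that C9 was the only carbonyl available to carbon nucleophiles.

**10 to 8 and 7.** The C9–H and C11–O bonds are cut (hydroboration–oxidation of the exocyclic alkene of 8), then C9=C11 (methylenation of ketone 7). This sequence is chosen over direct addition of a chain to the C9 ketone because hydroboration sets C9 by approach anti to the angular methyl, and it leaves C7=C8 in place. 7 is a bicyclic enone with only two stereocentres.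

**7 to 6.** The C3–C4 bond of ring A is cut. The forward step generates the tertiary C4 radical from the isopropenyl group by hydrogen-atom transfer and closes onto the vinyl sulfone. This also creates the second C4 methyl. A polar closure is not available for a quaternary C4. The trans ring fusion is already encoded in the trans C5/C10 substituents of 6.

**6 to 2, 3 and 4.** The C4–C5 and C1–C10 bonds are cut, the two bonds that join the arms of ring A to ring B. The precursors are the achiral dienone 2, the Grignard reagent 3 and the bis-sulfone 4. In 4 one sulfonyl group is the leaving group of the alkylation and the other becomes the radical acceptor of the next step. The forward reaction must select one enantiotopic enone face, add 1,4 and not 1,2, and alkylate the enolate on carbon, trans to the new C5 substituent.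

**2 to 1.** The two C6–O bonds of the ketal are traced to the phenol oxygen pattern of 1; oxidative dearomatisation in methanol makes 2 in one step.

## Roads not taken

**Alternative 1:** The cut is C6–C7, and ring B is closed last on a finished ring A by an intramolecular carbonyl-ene reaction. In the forward step the Lewis acid Me2AlCl activates the C6 aldehyde of the ene substrate A2, whose C9 carries a 2-propenyl group and the silyloxyethyl arm. The terminal alkene carbon C7 attacks the aldehyde and a C17 hydrogen moves to oxygen, giving the decalin A1 with the C6 hydroxyl and an exocyclic C8=C17 alkene. In two respects this road is better than the chosen one. The C6 carbinol and a handle for C17 arise in the ring-forming step itself, where the chosen plan needs a ketal hydrolysis, an equilibrating reduction and a late C–H oxidation. The C11–C12 arm also arrives with both carbons, which the chosen plan adds one at a time. The weak points lie before and after the key step. A2 holds three stereocentres (C5, C9 and quaternary C10) on a monocyclic ring and has to be assembled through a sigmatropic sequence with a separate source of absolute configuration. Nothing in A2 forces the aldehyde oxygen into the orientation that gives the equatorial C6 alcohol. The exocyclic alkene of A1 still has to be transposed to C7=C8 with oxidation at C17. The chosen plan sets against these advantages an enantioselective entry in two steps from a commodity phenol, with C5 and C10 fixed by one catalytic event and the C6 oxygen present from the start.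

**Alternative 2:** The cut is C9–C10. The β-keto ester A4 is made from the cheap ketone dihydro-β-ionone A5 and carries an 8-phenylmenthyl ester as chiral auxiliary, with the enantiomer chosen for the drawn configuration of A3. Mn(OAc)3 (trivalent manganese) oxidises A4 to the C9 radical, which adds 6-endo to C10 of the ring alkene, and the co-oxidant Cu(OAc)2 (divalent copper) turns the resulting C5 radical into the C5=C6 alkene of the bicyclic β-keto ester A3. This is the shortest way to a bicyclic core with the quaternary C10, only a few steps from A5. It also offers something the chosen plan lacks: hydroboration of C5=C6 from the face anti to the angular methyl would deliver H-5 and the C6 oxygen in the target's relative configuration in one step. The weak points are these. Absolute control rests on the facial bias of a stoichiometric auxiliary several atoms from the reacting centre. C8 arrives as a ketone without C17, and introducing C17 together with a C7=C8 alkene next to the doubly activated C9 invites the C8=C9 regioisomer. C11 is at the ester level and needs reduction and a five-carbon extension. The chosen plan answers with catalytic control of absolute configuration and with C17, C7=C8 and the C6 oxygen in place from the first intermediate.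

**Alternative 3:** The cut is C8–C9. The Michael substrate A7 has a β-keto ester chain on C5 and an (E)-enoate on C10. Cs2CO3 generates the C8 enolate, which adds to C9 of the enoate and gives the trans-decalin A6 with a C7 ketone, the C17 ester on C8 and a C11–C12 acetate arm on C9. In two respects this road is better. C17 enters at the ester level, so no C–H oxidation is needed. The reversible Michael addition would settle C9 in the equatorial, correct configuration while delivering both chain carbons. The weak points are these. The ring oxygen sits on C7, so the C6 hydroxyl needs a carbonyl transposition or a late allylic oxidation, with the same facial problem at C6. A7 requires a ring A bearing the C5/C10 pair, made by an asymmetric cycloaddition, and two chains built on it before the key step. The chosen plan counters with the correct oxygen position from the outset and far fewer bond constructions before the ring system exists; it pays with the late C17 oxidation.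

Key step: step 2

Assumptions (remarks on the chemistry):

- Labdane locants are used for all intermediates: C1–C10 ring carbons, C11–C16 chain on C9, C17 on C8. CIP descriptors in names refer to these locants. In every bicyclic compound H-5 is anti to the C10 methyl (trans fusion). From 9 onward C11 is syn to that methyl, and from 13 onward the C6 oxygen is anti to it.
- The sense of induction of the ferrocenyl bisphosphine with dienone 2 is not known. The ligand antipode that gives (5R) is to be fixed by the first experiment; both antipodes are commercial.
- The C2 sulfonyl centre of 7–10 is carried as a mixture of epimers, since it is removed in step 6.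

## Route

Step 1
Reactants: 1 4-methoxy-2,6-dimethylphenol
Product: 2 4,4-dimethoxy-2,6-dimethylcyclohexa-2,5-dien-1-one
Conditions: PhI(OAc)2 (1.1 equiv), MeOH, 0 °C → rt
Reagents that add atoms: methanol, CO
Why: Oxidative dearomatisation of a para-methoxyphenol by a hypervalent iodine reagent; the phenoxenium-type intermediate is trapped by methanol at the para carbon, and the two ortho methyl groups block ortho attack.

Step 2
Reactants: 2 4,4-dimethoxy-2,6-dimethylcyclohexa-2,5-dien-1-one; 3 isopropenylmagnesium bromide; 4 2,3-bis(phenylsulfonyl)prop-1-ene
Product: 6 (5R,6R)-4,4-dimethoxy-2,6-dimethyl-6-[2-(phenylsulfonyl)prop-2-en-1-yl]-5-(prop-1-en-2-yl)cyclohex-2-en-1-one, via bromomagnesium enolate 5 (not isolated)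
Conditions: CuBr·SMe2 (5 mol %), (R)-1-[(SP)-2-(diphenylphosphino)ferrocenyl]ethyldicyclohexylphosphine (6 mol %), 3 added slowly, t-BuOMe, −78 °C; then 4, THF/DMPU, −78 → −20 °C; aq. NH4Cl
Reagents that add atoms: none
Why: Proposed new method: the bisphosphine complex of monovalent copper takes up the isopropenyl group from 3, binds one of the two enantiotopic faces of an enone arm of 2, and passes through a trivalent copper σ-complex whose reductive elimination forms C4–C5 and leaves enolate 5; the closest known reactions are the copper/ferrocenyl-bisphosphine-catalysed enantioselective 1,4-addition of Grignard reagents to cyclic enones and the copper-catalysed desymmetrising addition of organozinc reagents to 4,4-dialkoxycyclohexa-2,5-dienones, neither shown for an alkenyl Grignard reagent on a 2,6-disubstituted dienone. Enolate 5 then adds to the unsubstituted alkene terminus of 4 and expels benzenesulfinate (addition–elimination, SN2′), which forms C1–C10. No ring is formed in this step. C5 is set by the catalyst, for which the choice of enone face is the one decision in the symmetric dienone. C10 is set by the substrate: the electrophile approaches the enolate face opposite the adjacent C5 isopropenyl group, so the methyl ends cis and the sulfonylallyl group trans to it, as a trans-decalin requires. The step needs 1,4- over 1,2-addition (copper catalysis, flanking methyl groups), C- over O-alkylation (soft Michael-type electrophile) and fast trapping of 5, because a protonated adduct could lose methanol and aromatise; the quaternary C10 of 6 closes that exit.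

Step 3
Reactants: 6 (5R,6R)-4,4-dimethoxy-2,6-dimethyl-6-[2-(phenylsulfonyl)prop-2-en-1-yl]-5-(prop-1-en-2-yl)cyclohex-2-en-1-one
Product: 7 sulfonyl decalin enone ketal [(5R,10R); trans-fused; C9 ketone; C7=C8 with methyl C17 on C8; C6 dimethyl ketal; C4 gem-dimethyl; C2–SO2Ph as both epimers]
Conditions: Fe(acac)3 (0.5 equiv), PhSiH3 (2.5 equiv), Na2HPO4, EtOH, 60 °C
Reagents that add atoms: none
Why: Hydrogen-atom transfer from an iron hydride to the electron-rich 1,1-disubstituted alkene gives the tertiary C4 radical (creating the second C4 methyl), which adds 6-endo in a Giese manner to the unsubstituted terminus C3 of the vinyl sulfone; the α-sulfonyl radical is then reduced and protonated. The trans fusion follows from the trans C5/C10 substituents of 6, and the C2 configuration is immaterial.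

Step 4
Reactants: 7 sulfonyl decalin enone ketal
Product: 8 exocyclic diene ketal [(5R,10R); C9=C11H2; C7=C8 with methyl on C8; C6 dimethyl ketal; C2–SO2Ph]
Conditions: Cp2TiMe2 (3 equiv), toluene, 70 °C, dark; basic alumina
Reagents that add atoms: dimethyltitanocene, C[Ti](C)(C1C=CC=C1)C1C=CC=C1
Why: Petasis methylenation; the thermally generated titanium methylidene is non-basic and small enough for the non-enolisable C9 ketone flanked by the quaternary C10, and it leaves the ketal and sulfone untouched.

Step 5
Reactants: 8 exocyclic diene ketal
Product: 10 C11 alcohol [(5R,9R,10S); CH2OH on C9 syn to the C10 methyl; C7=C8; C6 dimethyl ketal; C2–SO2Ph], via C11 alkylborane 9 (not isolated)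
Conditions: 9-BBN (2 equiv), THF, 0 °C → rt; then NaOH, H2O2, 0 °C
Reagents that add atoms: hydrogen peroxide, OO
Why: Hydroboration–oxidation; the bulky borane adds boron to the terminal C11 of the exocyclic alkene and spares the trisubstituted C7=C8. Hydrogen reaches C9 from the face opposite the axial C10 methyl, which places C11 syn to that methyl (equatorial) as in the target.

Step 6
Reactants: 10 C11 alcohol
Product: 12 hydroxy enone [(5R,9R,10S); C11–OH; C6 ketone conjugated with C7=C8; methyl on C8], via desulfonylated ketal alcohol 11 (not isolated)
Conditions: Mg turnings, MeOH, 50 °C; then 1 M HCl, THF, 0 °C → rt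
Reagents that add atoms: water, O
Why: Reductive desulfonylation by electron transfer from magnesium cleaves the C2–S bond at a stage with no reducible carbonyl; the aqueous acid then hydrolyses the allylic dimethyl ketal to the conjugated C6 enone.

Step 7
Reactants: 12 hydroxy enone
Product: 13 diol [(5R,6R,9R,10S); equatorial C6–OH anti to the C10 methyl; C11–OH; C7=C8]
Conditions: Al(OiPr)3 (3 equiv), i-PrOH/toluene, 85 °C, extended time with a trace of acetone retained
Reagents that add atoms: none
Why: Meerwein–Ponndorf–Verley reduction is 1,2-selective for enones and reversible through the Oppenauer back-reaction, so the C6 carbinol should settle as the equatorial epimer, which avoids the 1,3-diaxial contacts with the C10 methyl and the axial C4 methyl that burden the kinetic alcohol.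

Step 8
Reactants: 13 diol
Product: 14 hydroxy aldehyde [(5R,6R,9R,10R); C11 aldehyde on C9; C6–OH; C7=C8]
Conditions: TEMPO (10 mol %), PhI(OAc)2 (1.1 equiv), CH2Cl2, 0 °C; used crude
Reagents that add atoms: none
Why: Nitroxyl-catalysed oxidation takes the primary alcohol much faster than the hindered secondary allylic one and stops at the aldehyde under near-neutral conditions, which limits epimerisation at C9 and alkene migration in the β,γ-unsaturated aldehyde.

Step 9
Reactants: 14 hydroxy aldehyde
Product: 15 vinyl alcohol [(5R,6R,9R,10S); C11=C12 vinyl group on C9; C6–OH; C7=C8]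
Conditions: Ph3PCH3Br (3 equiv), KN(SiMe3)2 (2.9 equiv), THF, 0 °C; then 14, −78 → 0 °C
Reagents that add atoms: methyltriphenylphosphonium bromide, C[P+](c1ccccc1)(c1ccccc1)c1ccccc1.[Br-]
Why: Wittig methylenation; at low temperature, addition of the unstabilised ylide to the aldehyde should outrun α-deprotonation, and the excess ylide absorbs the C6 hydroxyl proton.

Step 10
Reactants: 15 vinyl alcohol
Product: 16 silyl ether [(5R,6R,9R,10S); C6–OSi(t-Bu)Me2; C9 vinyl; C7=C8]
Conditions: t-BuMe2SiOTf (1.5 equiv), 2,6-lutidine, CH2Cl2, −78 → 0 °C
Reagents that add atoms: tert-butyldimethylsilyl trifluoromethanesulfonate, CC(C)(C)[Si](C)(C)OS(=O)(=O)C(F)(F)F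
Why: Silylation of the hindered equatorial alcohol with a silyl triflate; the ether shields C6–OH from the selenium oxidant later and is removable by fluoride without base.

Step 11
Reactants: 17 methyl 4-hydroxybut-2-ynoate
Product: 18 methyl (Z)-4-hydroxy-3-iodobut-2-enoate
Conditions: LiI (1.5 equiv), AcOH (2 equiv), MeCN, 70 °C
Reagents that add atoms: lithium iodide, [Li+].[I-]
Why: Hydroiodination of a 2-ynoate; conjugate addition of iodide and anti protonation of the allenolate put iodine cis to the ester, and the hydroxymethyl group ends trans to the ester, so it cannot lactonise.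

Step 12
Reactants: 16 silyl ether; 18 methyl (Z)-4-hydroxy-3-iodobut-2-enoate
Product: 20 methyl (13E)-ent-6α-(tert-butyldimethylsilyloxy)-16-hydroxylabda-7,13-dien-15-oate, via C12 alkylborane 19 (not isolated)
Conditions: 9-BBN (1.5 equiv), THF, 0 °C → rt; then aq. Cs2CO3, 18, Pd(dppf)Cl2 (5 mol %), AsPh3 (10 mol %), DMF, rt
Reagents that add atoms: none
Why: B-alkyl Suzuki–Miyaura coupling; the borane takes the monosubstituted vinyl group at C12 in preference to the trisubstituted ring alkene, and the coupling with the β-iodo enoate forms C12–C13 with retention, so the chain ends cis to the ester (13E).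

Step 13
Reactants: 20 methyl (13E)-ent-6α-(tert-butyldimethylsilyloxy)-16-hydroxylabda-7,13-dien-15-oate
Product: 21 methyl (13E)-ent-6α-(tert-butyldimethylsilyloxy)-16-(formyloxy)labda-7,13-dien-15-oate
Conditions: acetic formic anhydride (2 equiv), pyridine, CH2Cl2, 0 °C
Reagents that add atoms: acetic formic anhydride, CC(=O)OC=O
Why: Acylation of the only free (primary allylic) hydroxyl; the mixed anhydride transfers the more electrophilic formyl group.

Step 14
Reactants: 21 methyl (13E)-ent-6α-(tert-butyldimethylsilyloxy)-16-(formyloxy)labda-7,13-dien-15-oate
Product: 22 methyl (13E)-ent-6α-(tert-butyldimethylsilyloxy)-16-(formyloxy)-17-oxolabda-7,13-dien-15-oate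
Conditions: SeO2 (2 equiv), 1,4-dioxane (dry), 80 °C
Reagents that add atoms: selenium dioxide, O=[Se]=O
Why: Riley allylic oxidation; an ene reaction at C7 with hydrogen transfer from C17, a [2,3]-sigmatropic shift and further oxidation of the allylic alcohol lead to the enal. The methyl on the more substituted alkene carbon, trans to C6, is the preferred site as in drim-7-enes, and the electron-poor side-chain alkene is inert.

Step 15
Reactants: 22 methyl (13E)-ent-6α-(tert-butyldimethylsilyloxy)-16-(formyloxy)-17-oxolabda-7,13-dien-15-oate
Product: 23 methyl (13E)-ent-16-(formyloxy)-6α-hydroxy-17-oxolabda-7,13-dien-15-oate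
Conditions: HF·pyridine, pyridine, THF, 0 °C → rt
Reagents that add atoms: none
Why: Fluoride-mediated desilylation under weakly acidic, non-nucleophilic conditions; the formate, enal and enoate should survive, and no stereocentre is touched.

## Compound list

1 | 4-methoxy-2,6-dimethylphenol | COc1cc(C)c(O)c(C)c1 | starting material
2 | 4,4-dimethoxy-2,6-dimethylcyclohexa-2,5-dien-1-one | COC1(OC)C=C(C)C(=O)C(C)=C1 | intermediate
3 | isopropenylmagnesium bromide | CC(=C)[Mg]Br | starting material
4 | 2,3-bis(phenylsulfonyl)prop-1-ene | C=C(CS(=O)(=O)c1ccccc1)S(=O)(=O)c1ccccc1 | starting material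
5 | bromomagnesium (3R)-4,4-dimethoxy-2,6-dimethyl-3-(prop-1-en-2-yl)cyclohexa-1,5-dien-1-olate (formed in the flask, not isolated) | Br[Mg]OC1=C(C)[C@@H](C(C)=C)C(OC)(OC)C=C1C | intermediate
6 | (5R,6R)-4,4-dimethoxy-2,6-dimethyl-6-[2-(phenylsulfonyl)prop-2-en-1-yl]-5-(prop-1-en-2-yl)cyclohex-2-en-1-one | O=C1C(C)=CC(OC)(OC)[C@H](C(C)=C)[C@@]1(C)CC(=C)S(=O)(=O)c2ccccc2 | intermediate
7 | sulfonyl decalin enone ketal: (5R,10R) trans-decalin, C9 ketone, C7=C8 with methyl C17, C6(OCH3)2, C4 gem-dimethyl, C10 methyl, C2–SO2Ph (both epimers) | O=C1C(C)=CC(OC)(OC)[C@@H]2C(C)(C)CC(S(=O)(=O)c3ccccc3)C[C@@]12C | intermediate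
8 | exocyclic diene ketal: as 7 with C9=C11H2 in place of the ketone, (5R,10R) | C=C1C(C)=CC(OC)(OC)[C@@H]2C(C)(C)CC(S(=O)(=O)c3ccccc3)C[C@@]12C | intermediate
9 | C11 alkylborane: 9-borabicyclo[3.3.1]nonan-9-yl on C11 of the hydroborated diene, (5R,9R,10S) (formed in the flask, not isolated) | C1CCC2CCCC1B2C[C@@H]3C(C)=CC(OC)(OC)[C@@H]4C(C)(C)CC(S(=O)(=O)c5ccccc5)C[C@@]34C | intermediate
10 | C11 alcohol: (5R,9R,10S), CH2OH on C9 syn to the C10 methyl, C7=C8, C6(OCH3)2, C2–SO2Ph | OC[C@@H]1C(C)=CC(OC)(OC)[C@@H]2C(C)(C)CC(S(=O)(=O)c3ccccc3)C[C@@]12C | intermediate
11 | desulfonylated ketal alcohol: (5R,9R,10S), C11–OH, C7=C8, C6(OCH3)2 (formed in the flask, not isolated) | OC[C@@H]1C(C)=CC(OC)(OC)[C@@H]2C(C)(C)CCC[C@@]12C | intermediate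
12 | hydroxy enone: (5R,9R,10S), C11–OH, C6 ketone, C7=C8 with methyl C17 | OC[C@@H]1C(C)=CC(=O)[C@@H]2C(C)(C)CCC[C@@]12C | intermediate
13 | diol: (5R,6R,9R,10S), C6–OH anti to the C10 methyl, C11–OH, C7=C8 | OC[C@@H]1C(C)=C[C@@H](O)[C@@H]2C(C)(C)CCC[C@@]12C | intermediate
14 | hydroxy aldehyde: (5R,6R,9R,10R), C11 aldehyde on C9, C6–OH, C7=C8 | O=C[C@@H]1C(C)=C[C@@H](O)[C@@H]2C(C)(C)CCC[C@@]12C | intermediate
15 | vinyl alcohol: (5R,6R,9R,10S), C11=C12 vinyl on C9, C6–OH, C7=C8 | C=C[C@@H]1C(C)=C[C@@H](O)[C@@H]2C(C)(C)CCC[C@@]12C | intermediate
16 | silyl ether: (5R,6R,9R,10S), C6–OSi(t-Bu)Me2, C9 vinyl, C7=C8 | C=C[C@@H]1C(C)=C[C@@H](O[Si](C)(C)C(C)(C)C)[C@@H]2C(C)(C)CCC[C@@]12C | intermediate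
17 | methyl 4-hydroxybut-2-ynoate | COC(=O)C#CCO | starting material
18 | methyl (Z)-4-hydroxy-3-iodobut-2-enoate | COC(=O)/C=C(\I)CO | intermediate
19 | C12 alkylborane: 9-borabicyclo[3.3.1]nonan-9-yl on C12 of hydroborated 16, (5R,6R,9R,10S) (formed in the flask, not isolated) | C1CCC2CCCC1B2CC[C@@H]3C(C)=C[C@@H](O[Si](C)(C)C(C)(C)C)[C@@H]4C(C)(C)CCC[C@@]34C | intermediate
20 | methyl (13E)-ent-6α-(tert-butyldimethylsilyloxy)-16-hydroxylabda-7,13-dien-15-oate, (5R,6R,9R,10S) | COC(=O)/C=C(\CC[C@@H]1C(C)=C[C@@H](O[Si](C)(C)C(C)(C)C)[C@@H]2C(C)(C)CCC[C@@]12C)CO | intermediate
21 | methyl (13E)-ent-6α-(tert-butyldimethylsilyloxy)-16-(formyloxy)labda-7,13-dien-15-oate, (5R,6R,9R,10S) | COC(=O)/C=C(\CC[C@@H]1C(C)=C[C@@H](O[Si](C)(C)C(C)(C)C)[C@@H]2C(C)(C)CCC[C@@]12C)COC=O | intermediate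
22 | methyl (13E)-ent-6α-(tert-butyldimethylsilyloxy)-16-(formyloxy)-17-oxolabda-7,13-dien-15-oate, (5R,6R,9S,10S) | COC(=O)/C=C(\CC[C@@H]1C(C=O)=C[C@@H](O[Si](C)(C)C(C)(C)C)[C@@H]2C(C)(C)CCC[C@@]12C)COC=O | intermediate
23 | methyl (13E)-ent-16-(formyloxy)-6α-hydroxy-17-oxolabda-7,13-dien-15-oate, (5R,6R,9S,10S) | COC(=O)/C=C(\CC[C@@H]1C(C=O)=C[C@@H](O)[C@@H]2C(C)(C)CCC[C@@]12C)COC=O | target

## Step count and risk

Total: 15 steps. Longest linear sequence: 14 steps (steps 1–10 and 12–15, from 1 to 23); step 11 prepares the side-chain fragment.

**Step 2 (key step, proposed new method).** The most likely failures are poor discrimination between the two enone faces, or 1,2-addition, because an sp2 Grignard reagent meets an α-methylated dienone for which the catalyst was not developed. A second failure is slow C-alkylation of the hindered bromomagnesium enolate, after which protonation on work-up and loss of methanol would aromatise the adduct. The fallback uses only known reaction types, sets out from 2 and returns at 6. Grignard reagent 3 is added to 2 with CuBr·SMe2 (no chiral ligand) and Me3SiCl in THF at −78 °C, and the adduct is isolated as the racemic trimethylsilyl enol ether F1. MeLi in THF releases the more reactive lithium enolate, which is alkylated with 4 to racemic 6. Preparative chromatography on a chiral stationary phase then separates 6 from its mirror-image ketone F2. The price is half the material.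

**Step 7.** Hydride transfer at the hindered C6 may be slow, and the kinetic axial carbinol may equilibrate incompletely. The hot aluminium alkoxide may also trigger loss of formaldehyde from the γ-hydroxymethyl enone (vinylogous retro-aldol) or epimerisation at C9 through the dienolate. The fallback sets out from 12 and returns at 13. Luche reduction (NaBH4, CeCl3·7H2O, MeOH, −78 °C) delivers hydride anti to the C10 methyl and gives the axial C6 epimer of the diol F3. A Mitsunobu reaction with 4-nitrobenzoic acid, PPh3 and diisopropyl azodicarboxylate inverts C6 (the open face is the one the nucleophile needs) and also esterifies C11, giving the bis(4-nitrobenzoate) F4. Methanolysis with K2CO3 in MeOH then yields 13.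

**Step 9.** The ylide may deprotonate the hindered, β,γ-unsaturated aldehyde instead of adding to it, with epimerisation at C9 or migration of C7=C8 into conjugation. The fallback avoids any C11 aldehyde, sets out from 13 and returns at 20, replacing steps 8–12. Selective iodination of the primary hydroxyl (I2, PPh3, imidazole) gives iodo alcohol F5, and silylation as in step 10 gives iodo silyl ether F6. The dianion of methyl acetoacetate (NaH, then n-BuLi, THF, 0 °C) is alkylated at its terminal carbon by F6, which adds C12–C15 in one step as β-keto ester F7. Enol triflate formation under non-chelating conditions (Tf2O, aqueous Me4NOH, hexane) gives the (E)-enol triflate F8, with the triflate trans to the ester. A Stille coupling with Bu3SnCH2OH (Pd(PPh3)4, LiCl, dioxane) replaces the triflate by CH2OH with retention and gives 20. The alkylation step of this fallback carries its own elimination risk at C11.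

**Step 14.** The ene step may be slow because the allylic silyloxy group deactivates and shields C7. The reaction may stall at the C17 alcohol, or the formate may not survive the hot, slightly acidic medium. The fallback sets out from 21 and returns at 22. Epoxidation with m-chloroperbenzoic acid (NaHCO3, CH2Cl2, 0 °C) takes the electron-rich ring alkene from the face anti to the C10 methyl and gives 7,8-epoxide F9. Homolytic opening by trivalent titanium (Cp2TiCl, generated from Cp2TiCl2 and Mn dust) at the tertiary C8, followed by β-hydrogen loss from C17, gives the exocyclic allylic alcohol F10. SOCl2 in ether converts F10 with allylic transposition into the primary 17-chloride F11, which restores C7=C8. N-methylmorpholine N-oxide in MeCN then oxidises F11 to enal 22.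

## Further compounds

F1 | step 2 | racemic [4,4-dimethoxy-2,6-dimethyl-3-(prop-1-en-2-yl)cyclohexa-1,5-dien-1-yl]oxy(trimethyl)silane | C[Si](C)(C)OC1=C(C)C(C(C)=C)C(OC)(OC)C=C1C
F2 | step 2 | (5S,6S)-4,4-dimethoxy-2,6-dimethyl-6-[2-(phenylsulfonyl)prop-2-en-1-yl]-5-(prop-1-en-2-yl)cyclohex-2-en-1-one (enantiomer of 6) | O=C1C(C)=CC(OC)(OC)[C@@H](C(C)=C)[C@]1(C)CC(=C)S(=O)(=O)c2ccccc2
F3 | step 7 | C6 epimer of diol 13 (axial C6–OH syn to the C10 methyl) | OC[C@@H]1C(C)=C[C@H](O)[C@@H]2C(C)(C)CCC[C@@]12C
F4 | step 7 | bis(4-nitrobenzoate) of diol 13 (C6 ester anti to the C10 methyl) | O=C(OC[C@@H]1C(C)=C[C@@H](OC(=O)c3ccc(cc3)[N+](=O)[O-])[C@@H]2C(C)(C)CCC[C@@]12C)c4ccc(cc4)[N+](=O)[O-]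
F5 | step 9 | C11 iodide of diol 13 (C6–OH free) | IC[C@@H]1C(C)=C[C@@H](O)[C@@H]2C(C)(C)CCC[C@@]12C
F6 | step 9 | C11 iodide with C6 tert-butyldimethylsilyl ether | IC[C@@H]1C(C)=C[C@@H](O[Si](C)(C)C(C)(C)C)[C@@H]2C(C)(C)CCC[C@@]12C
F7 | step 9 | methyl ent-6α-(tert-butyldimethylsilyloxy)-13-oxo-16-norlabd-7-en-15-oate (β-keto ester) | COC(=O)CC(=O)CC[C@@H]1C(C)=C[C@@H](O[Si](C)(C)C(C)(C)C)[C@@H]2C(C)(C)CCC[C@@]12C
F8 | step 9 | (E)-enol triflate of F7 (triflate on C13 trans to the ester) | COC(=O)/C=C(\CC[C@@H]1C(C)=C[C@@H](O[Si](C)(C)C(C)(C)C)[C@@H]2C(C)(C)CCC[C@@]12C)OS(=O)(=O)C(F)(F)F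
F9 | step 14 | 7,8-epoxide of 21 (oxygen anti to the C10 methyl) | COC(=O)/C=C(\CC[C@@H]1[C@@]3(C)O[C@H]3[C@@H](O[Si](C)(C)C(C)(C)C)[C@@H]2C(C)(C)CCC[C@@]12C)COC=O
F10 | step 14 | 7-hydroxy-8(17)-ene isomer (exocyclic allylic alcohol from F9) | COC(=O)/C=C(\CC[C@@H]1C(=C)[C@@H](O)[C@@H](O[Si](C)(C)C(C)(C)C)[C@@H]2C(C)(C)CCC[C@@]12C)COC=O
F11 | step 14 | 17-chloro derivative of 21 (primary allylic chloride, C7=C8) | COC(=O)/C=C(\CC[C@@H]1C(CCl)=C[C@@H](O[Si](C)(C)C(C)(C)C)[C@@H]2C(C)(C)CCC[C@@]12C)COC=O
A1 | alternative 1 | ene product: trans-decalin with equatorial C6–OH, exocyclic C8=C17 alkene and silyloxyethyl arm on C9 | CC(C)(C)[Si](C)(C)OCC[C@@H]1C(=C)C[C@@H](O)[C@@H]2C(C)(C)CCC[C@@]12C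
A2 | alternative 1 | ene substrate: cyclohexane carbaldehyde (C6 aldehyde on C5) with the 2-propenyl-bearing C9 on quaternary C10 | CC(C)(C)[Si](C)(C)OCC[C@H](C(C)=C)[C@]1(C)CCCC(C)(C)[C@H]1C=O
A3 | alternative 2 | bicyclic β-keto ester (8-phenylmenthyl ester) with C8 ketone, quaternary C10 and C5=C6 alkene (the auxiliary is drawn without stereodescriptors here and in A4) | CC(C)(c1ccccc1)C2CCC(C)CC2OC(=O)[C@@H]3C(=O)CC=C4C(C)(C)CCC[C@@]34C
A4 | alternative 2 | 8-phenylmenthyl 3-oxo-5-(2,6,6-trimethylcyclohex-1-en-1-yl)pentanoate | CC(C)(c1ccccc1)C2CCC(C)CC2OC(=O)CC(=O)CCC3=C(C)CCCC3(C)C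
A5 | alternative 2 | dihydro-β-ionone | CC(=O)CCC1=C(C)CCCC1(C)C
A6 | alternative 3 | Michael product: trans-decalin with C7 ketone, C17 methyl ester on C8 and methyl acetate arm on C9 | COC(=O)C[C@@H]1[C@@H](C(=O)OC)C(=O)C[C@@H]2C(C)(C)CCC[C@@]12C
A7 | alternative 3 | Michael substrate: cyclohexane with β-keto ester chain on C5 and (E)-enoate on quaternary C10 | COC(=O)/C=C/[C@]1(C)CCCC(C)(C)[C@H]1CC(=O)CC(=O)OC
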